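**Plan**

1. Retrosynthetic cuts: the two O-benzyl groups come off last; the enal is traced back to a 3-methylene tetralin (C4–H removed, C9 oxygenated); then C1–C2 and C1–C8a are cut together, leaving benzyl vanillin (C1 with ring C) and a Z-allylsilane that holds C2, C3, C9, C4 and ring A.
2. Enabling feature: C1, the CH that carries guaiacyl ring C, has only two other bonds, one to C2 (the CH with the CH2OAc arm, next to C3 which bears formyl carbon C9) and one to C8a of ring A, para to the C6 methoxy group. C1 is therefore an aromatic aldehyde carbon placed between an allylsilane terminus and an activated arene position.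
3. The silane is cut at C3–CH2Si (Kumada coupling), at C3–I/C2–H (hydroalumination–iodination) and at C4–alkyne (copper coupling), back to a vanillin-derived benzyl bromide, propargyl alcohol and Me3SiCH2MgCl.
4. Forward: the chain is joined linearly (steps 1–7); rings A and C are vanillin rings; ring B is the only ring made and closes in step 8; steps 9–11 adjust the oxidation level and the protecting groups.
5. Stereochemistry: C2 comes from the chiral counteranion of the acid catalyst in the allylation of step 8; C1 is set trans to C2 by the substrate during ring closure; neither centre is touched afterwards.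

Key step: step 8

Assumption: skeleton numbering is C1 (CH–aryl), C2 (CH–CH2O), C3, C4, C4a, C5–C8, C8a, with C9 the exocyclic carbon on C3; the target is the trans (1S,2R) isomer.
Assumption: the acid catalyst for step 8 is defined as the antipode that delivers 2R; its sense of induction for this substrate class is not established.
Remark: the primary alcohol is carried as a triisopropylsilyl (TIPS) ether, because its hindered, weakly basic oxygen should resist ionisation of the allylic C–O bond under the acidic conditions of step 8.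

**Step 1**
Reactants: 1 vanillin
Product: 2 4-(benzyloxy)-3-methoxybenzaldehyde (benzyl vanillin)
Conditions: BnBr, K2CO3, DMF, rt
Reagents that add atoms: benzyl bromide, BrCc1ccccc1
Why: Williamson ether synthesis, the phenoxide displacing bromide from benzyl bromide while the aldehyde is untouched.

**Step 2**
Reactants: 2 4-(benzyloxy)-3-methoxybenzaldehyde
Product: 3 [4-(benzyloxy)-3-methoxyphenyl]methanol
Conditions: NaBH4, MeOH, 0 °C
Reagents that add atoms: none
Why: borohydride reduction of an aryl aldehyde, to which the benzyl and methyl ethers are inert.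

**Step 3**
Reactants: 3 [4-(benzyloxy)-3-methoxyphenyl]methanol
Product: 4 1-(benzyloxy)-4-(bromomethyl)-2-methoxybenzene
Conditions: PBr3, CH2Cl2, 0 °C; used at once
Reagents that add atoms: phosphorus tribromide, BrP(Br)Br
Why: deoxybromination of an activated benzylic alcohol through its phosphite ester, the labile electron-rich bromide being taken on without storage.

**Step 4**
Reactants: 4 1-(benzyloxy)-4-(bromomethyl)-2-methoxybenzene; 5 propargyl alcohol
Product: 6 4-[4-(benzyloxy)-3-methoxyphenyl]but-2-yn-1-ol
Conditions: CuI (10 mol %), Cs2CO3, MeCN, rt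
Reagents that add atoms: none
Why: copper-acetylide alkylation (sp–sp3 coupling of a terminal alkyne with a benzylic halide), in which the carbonate is too weak a base to alkylate the free hydroxyl or to isomerise the skipped aryl-alkyne.

**Step 5**
Reactants: 6 4-[4-(benzyloxy)-3-methoxyphenyl]but-2-yn-1-ol
Product: 8 (Z)-4-[4-(benzyloxy)-3-methoxyphenyl]-3-iodobut-2-en-1-ol, via cyclic alkenylalanate 7 (not isolated)
Conditions: NaAlH2(OCH2CH2OMe)2, THF, 0 °C → rt; EtOAc; then I2, THF, −78 → 0 °C
Reagents that add atoms: iodine, II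
Why: alkoxide-directed trans-hydroalumination of a propargylic alcohol puts hydride on C2 and aluminium on C3 in the five-membered chelate 7, and iodinolysis of the C–Al bond with retention fixes the alkene as Z (iodine cis to CH2OH).

**Step 6**
Reactants: 8 (Z)-4-[4-(benzyloxy)-3-methoxyphenyl]-3-iodobut-2-en-1-ol
Product: 9 {[(Z)-4-[4-(benzyloxy)-3-methoxyphenyl]-3-iodobut-2-en-1-yl]oxy}triisopropylsilane
Conditions: TIPSCl, imidazole, DMF, rt
Reagents that add atoms: chlorotriisopropylsilane, CC(C)[Si](Cl)(C(C)C)C(C)C
Why: standard imidazole-mediated silylation of a primary allylic alcohol, which does not affect the vinyl iodide or its geometry.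

**Step 7**
Reactants: 9 {[(Z)-4-[4-(benzyloxy)-3-methoxyphenyl]-3-iodobut-2-en-1-yl]oxy}triisopropylsilane; 10 (trimethylsilyl)methylmagnesium chloride
Product: 11 {[(Z)-4-[4-(benzyloxy)-3-methoxyphenyl]-3-[(trimethylsilyl)methyl]but-2-en-1-yl]oxy}triisopropylsilane
Conditions: Pd(PPh3)4 (5 mol %), THF, rt → 50 °C
Reagents that add atoms: none
Why: Kumada–Corriu cross-coupling, in which oxidative addition and reductive elimination both retain the alkene geometry and the Grignard reagent has no β-hydrogen, so the Z-allylsilane (CH2SiMe3 cis to CH2OTIPS) results.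

**Step 8**
Reactants: 11 {[(Z)-4-[4-(benzyloxy)-3-methoxyphenyl]-3-[(trimethylsilyl)methyl]but-2-en-1-yl]oxy}triisopropylsilane; 2 4-(benzyloxy)-3-methoxybenzaldehyde
Product: 14 (1S,2R)-7-(benzyloxy)-1-[4-(benzyloxy)-3-methoxyphenyl]-6-methoxy-3-methylidene-2-[(triisopropylsilyloxy)methyl]-1,2,3,4-tetrahydronaphthalene, via homoallylic trimethylsilyl ether 12 (not isolated), via benzylic cation 13 (not isolated)
Conditions: IDPi acid [imidodiphosphorimidate from two homochiral 3,3′-diaryl-BINOL units with P=N–SO2CF3 groups, Ar = 3,5-(CF3)2C6H3] (5 mol %; the antipode that gives the 2R product), 5 Å MS, toluene, −60 → −20 °C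
Reagents that add atoms: none
Why: Proposed new method: the silylated acid turns aldehyde 2 into a silyloxocarbenium ion held in the pocket of the chiral anion, the γ-carbon (C2) of silane 11 attacks it in an SE2′ Hosomi–Sakurai step that expels Me3Si and leaves the exocyclic methylene, the para-benzyloxybenzylic silyl ether 12 then ionises to cation 13 and ring A captures it at C8a; the closest known reactions are the imidodiphosphorimidate-catalysed asymmetric Hosomi–Sakurai allylation of aromatic aldehydes and Lewis-acid Sakurai or Prins additions followed by Friedel–Crafts closure to 1-aryltetralins. Ring B closes by a six-membered cationic Friedel–Crafts alkylation in which the arene bond C4a–C8a is endocyclic (6-endo with respect to the arene), at the position ortho to the tether and para to the C6 methoxy group. C2 is set in the allylation by the catalyst-bound aldehyde face acting together with the fixed Z geometry of 11 in an open antiperiplanar transition state, and C1, planar in 13, is set by C2 in a chair-like closure that keeps the aryl group and the CH2OTIPS arm pseudo-equatorial and trans. The step therefore needs high enantiofacial selectivity at the γ-carbon of the silane, not merely at the aldehyde carbon, plus para regioselectivity on ring A; these rest on the single alkene geometry of 11, the directing C6 methoxy group and the hindered TIPS ether that resists ionisation and 1,4-elimination. The proton released on rearomatisation ionises the next silyl ether, so silicon leaves as trimethylsilanol, and the sieves hold back water that would otherwise cause protodesilylation of 11.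

**Step 9**
Reactants: 14 (1S,2R)-7-(benzyloxy)-1-[4-(benzyloxy)-3-methoxyphenyl]-6-methoxy-3-methylidene-2-[(triisopropylsilyloxy)methyl]-1,2,3,4-tetrahydronaphthalene
Product: 15 [(1S,2R)-7-(benzyloxy)-1-[4-(benzyloxy)-3-methoxyphenyl]-6-methoxy-3-methylidene-1,2,3,4-tetrahydronaphthalen-2-yl]methanol
Conditions: TBAF, THF, rt
Reagents that add atoms: none
Why: fluoride-driven Si–O cleavage of a primary silyl ether, which leaves the benzyl ethers, the isolated alkene and both stereocentres untouched.

**Step 10**
Reactants: 15 [(1S,2R)-7-(benzyloxy)-1-[4-(benzyloxy)-3-methoxyphenyl]-6-methoxy-3-methylidene-1,2,3,4-tetrahydronaphthalen-2-yl]methanol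
Product: 19 [(1S,2R)-7-(benzyloxy)-1-[4-(benzyloxy)-3-methoxyphenyl]-3-formyl-6-methoxy-1,2-dihydronaphthalen-2-yl]methyl acetate, via acetate 16 (not isolated), via allylic hydroperoxide 17 (not isolated), via peracetate 18 (not isolated)
Conditions: Ac2O (3 equiv), pyridine, DMAP, CH2Cl2, rt; then 5,10,15,20-tetraphenylporphyrin, O2, hν (visible), 0 °C → rt
Reagents that add atoms: acetic anhydride, CC(=O)OC(C)=O; dioxygen, O=O
Why: DMAP-catalysed acetylation is followed by a Schenck ene reaction of singlet oxygen, which should take the aligned pseudo-axial benzylic C4–H (giving the arene-conjugated C3=C4 alkene and the C9 hydroperoxide) and not the tertiary C2–H (which, like other isopropyl-type allylic hydrogens, lies near the alkene plane), and the peracetate formed in situ then loses acetic acid in a Kornblum–DeLaMare-type elimination to the enal, which also deactivates the new styrene towards further oxidation.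

**Step 11**
Reactants: 19 [(1S,2R)-7-(benzyloxy)-1-[4-(benzyloxy)-3-methoxyphenyl]-3-formyl-6-methoxy-1,2-dihydronaphthalen-2-yl]methyl acetate
Product: 20 [(1S,2R)-3-formyl-7-hydroxy-1-(4-hydroxy-3-methoxyphenyl)-6-methoxy-1,2-dihydronaphthalen-2-yl]methyl acetate (target)
Conditions: BCl3, C6HMe5, CH2Cl2, −78 °C; then MeOH, aq. NaHCO3
Reagents that add atoms: none
Why: Lewis-acid debenzylation of aryl benzyl ethers with pentamethylbenzene as a non-basic benzyl-cation scavenger, which at −78 °C should spare the methyl ethers, the acetate, the enal and the stereocentres, where hydrogenolysis would reduce the alkene.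

**Compound list**

1 | vanillin (4-hydroxy-3-methoxybenzaldehyde) | COc1cc(C=O)ccc1O | starting material
2 | 4-(benzyloxy)-3-methoxybenzaldehyde (benzyl vanillin) | COc1cc(C=O)ccc1OCc1ccccc1 | intermediate
3 | [4-(benzyloxy)-3-methoxyphenyl]methanol | COc1cc(CO)ccc1OCc1ccccc1 | intermediate
4 | 1-(benzyloxy)-4-(bromomethyl)-2-methoxybenzene | COc1cc(CBr)ccc1OCc1ccccc1 | intermediate
5 | propargyl alcohol | C#CCO | starting material
6 | 4-[4-(benzyloxy)-3-methoxyphenyl]but-2-yn-1-ol | COc1cc(CC#CCO)ccc1OCc1ccccc1 | intermediate
7 | sodium alkoxy(alkenyl)aluminate chelate (five-membered ring O–Al–C3=C2–CH2, two 2-methoxyethoxy groups on Al, arylmethyl on C3) | [Na+].COCCO[Al-]1(OCCOC)OCC=C1Cc1ccc(OCc2ccccc2)c(OC)c1 | intermediate (not isolated)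
8 | (Z)-4-[4-(benzyloxy)-3-methoxyphenyl]-3-iodobut-2-en-1-ol | I/C(Cc1ccc(OCc2ccccc2)c(OC)c1)=C\CO | intermediate
9 | {[(Z)-4-[4-(benzyloxy)-3-methoxyphenyl]-3-iodobut-2-en-1-yl]oxy}triisopropylsilane | I/C(Cc1ccc(OCc2ccccc2)c(OC)c1)=C\CO[Si](C(C)C)(C(C)C)C(C)C | intermediate
10 | (trimethylsilyl)methylmagnesium chloride | C[Si](C)(C)C[Mg]Cl | starting material
11 | {[(Z)-4-[4-(benzyloxy)-3-methoxyphenyl]-3-[(trimethylsilyl)methyl]but-2-en-1-yl]oxy}triisopropylsilane | C[Si](C)(C)C/C(Cc1ccc(OCc2ccccc2)c(OC)c1)=C\CO[Si](C(C)C)(C(C)C)C(C)C | intermediate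
12 | (2R)-1,4-bis[4-(benzyloxy)-3-methoxyphenyl]-3-methylidene-2-[(triisopropylsilyloxy)methyl]butyl trimethylsilyl ether (carbinol carbon either configuration) | C=C(Cc1ccc(OCc2ccccc2)c(OC)c1)[C@@H](C(O[Si](C)(C)C)c1ccc(OCc2ccccc2)c(OC)c1)CO[Si](C(C)C)(C(C)C)C(C)C | intermediate (not isolated)
13 | para-benzyloxybenzylic cation at C1 derived from 12 (ion pair with the catalyst anion, C2 as in 12) | C=C(Cc1ccc(OCc2ccccc2)c(OC)c1)[C@@H]([CH+]c1ccc(OCc2ccccc2)c(OC)c1)CO[Si](C(C)C)(C(C)C)C(C)C | intermediate (not isolated)
14 | (1S,2R)-7-(benzyloxy)-1-[4-(benzyloxy)-3-methoxyphenyl]-6-methoxy-3-methylidene-2-[(triisopropylsilyloxy)methyl]-1,2,3,4-tetrahydronaphthalene (trans) | COc1cc([C@H]2c3cc(OCc4ccccc4)c(OC)cc3CC(=C)[C@@H]2CO[Si](C(C)C)(C(C)C)C(C)C)ccc1OCc1ccccc1 | intermediate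
15 | [(1S,2R)-7-(benzyloxy)-1-[4-(benzyloxy)-3-methoxyphenyl]-6-methoxy-3-methylidene-1,2,3,4-tetrahydronaphthalen-2-yl]methanol | COc1cc([C@H]2c3cc(OCc4ccccc4)c(OC)cc3CC(=C)[C@@H]2CO)ccc1OCc1ccccc1 | intermediate
16 | [(1S,2R)-7-(benzyloxy)-1-[4-(benzyloxy)-3-methoxyphenyl]-6-methoxy-3-methylidene-1,2,3,4-tetrahydronaphthalen-2-yl]methyl acetate | COc1cc([C@H]2c3cc(OCc4ccccc4)c(OC)cc3CC(=C)[C@@H]2COC(C)=O)ccc1OCc1ccccc1 | intermediate (not isolated)
17 | [(1S,2R)-7-(benzyloxy)-1-[4-(benzyloxy)-3-methoxyphenyl]-3-(hydroperoxymethyl)-6-methoxy-1,2-dihydronaphthalen-2-yl]methyl acetate | COc1cc([C@H]2c3cc(OCc4ccccc4)c(OC)cc3C=C(COO)[C@@H]2COC(C)=O)ccc1OCc1ccccc1 | intermediate (not isolated)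
18 | [(1S,2R)-3-[(acetylperoxy)methyl]-7-(benzyloxy)-1-[4-(benzyloxy)-3-methoxyphenyl]-6-methoxy-1,2-dihydronaphthalen-2-yl]methyl acetate | COc1cc([C@H]2c3cc(OCc4ccccc4)c(OC)cc3C=C(COOC(C)=O)[C@@H]2COC(C)=O)ccc1OCc1ccccc1 | intermediate (not isolated)
19 | [(1S,2R)-7-(benzyloxy)-1-[4-(benzyloxy)-3-methoxyphenyl]-3-formyl-6-methoxy-1,2-dihydronaphthalen-2-yl]methyl acetate | COc1cc([C@H]2c3cc(OCc4ccccc4)c(OC)cc3C=C(C=O)[C@@H]2COC(C)=O)ccc1OCc1ccccc1 | intermediate
20 | [(1S,2R)-3-formyl-7-hydroxy-1-(4-hydroxy-3-methoxyphenyl)-6-methoxy-1,2-dihydronaphthalen-2-yl]methyl acetate | COc1cc([C@H]2c3cc(O)c(OC)cc3C=C(C=O)[C@@H]2COC(C)=O)ccc1O | target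

**Step count**

Total steps: 11. Longest linear sequence: 11 steps from vanillin (compound 2 lies on the main line and is used a second time in step 8).

**Steps most likely to fail**

Step 8 (proposed new method, highest risk). Chirality may be transferred to C2 only incompletely, because both the aldehyde face and the relative topicity of the allylation must be controlled. The silane may also be lost by protodesilylation from the proton set free on ring closure, or by 1,4-elimination of the allylic ether. The fallback uses known chemistry and sets out from 11 and 2, with the two bond formations run separately and without a chiral catalyst. BF3·OEt2 in CH2Cl2 at −78 °C effects a classical Hosomi–Sakurai allylation to the racemic homoallylic alcohol F1; its diastereomer mixture is irrelevant because C1 is ionised next. Catalytic FeCl3 in CH2Cl2 then closes ring B by intramolecular Friedel–Crafts alkylation of the benzylic alcohol to the racemic trans tetralin F2, and TBAF in THF gives the racemic alcohol F3. A lipase-catalysed kinetic resolution (Burkholderia cepacia lipase, vinyl acetate, tert-butyl methyl ether) acetylates one enantiomer, at the cost of half the material. The (1S,2R) acetate is compound 16, where the route is rejoined for the photooxygenation stage of step 10, and the unreacted (1R,2S) alcohol F4 is removed by chromatography. If the enzyme prefers the antipode, the recovered alcohol is 15 itself and enters step 10 unchanged.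

Step 10. Hydrogen abstraction may occur at C2 in place of C4, which would erase the C2 stereocentre; the ene reaction of a 1,1-disubstituted alkene may be slow; and the electron-rich arenes or the product styrene may be oxidised. The fallback sets out from 14 and replaces the photooxygenation by an epoxide route. mCPBA with NaHCO3 in CH2Cl2 at 0 °C epoxidises the exocyclic alkene to the spiro-epoxide F5, whose epoxide carbon is a mixture of no consequence. Diethylaluminium 2,2,6,6-tetramethylpiperidide (Et2AlNC9H18) in toluene at 0 °C isomerises the epoxide by syn removal of a benzylic C4 hydrogen to the allylic alcohol F6. MnO2 in CH2Cl2 oxidises this to the enal silyl ether F7, HF·pyridine in THF removes the TIPS group to give the hydroxy enal F8, and Ac2O with pyridine then gives 19, where the route is rejoined.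

Step 11. Lewis-acid side reactions may occur at the last stage: loss of a methyl ether next to a freed phenol, cleavage of the acetate on quenching, or acid-induced aromatisation of the dihydronaphthalene. The fallback sets out from 15 and removes the benzyl groups before the sensitive enal exists. Lithium 4,4′-di-tert-butylbiphenylide in THF at −78 °C cleaves both aryl benzyl ethers by electron transfer and gives the triol F9 with the isolated alkene intact. The one-pot conditions of step 10 then peracetylate it to the triacetate F10 and carry this through the hydroperoxide F11 and the peracetate F12 to the triacetate enal F13. NH4OAc in aqueous MeOH at rt cleaves only the two aryl acetates and gives 20.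

**Further compounds**

F1 | step 8 | racemic 1,4-bis[4-(benzyloxy)-3-methoxyphenyl]-3-methylidene-2-[(triisopropylsilyloxy)methyl]butan-1-ol (diastereomer mixture) | C=C(Cc1ccc(OCc2ccccc2)c(OC)c1)C(CO[Si](C(C)C)(C(C)C)C(C)C)C(O)c1ccc(OCc2ccccc2)c(OC)c1
F2 | step 8 | racemic trans (1S*,2R*) form of tetralin 14 | COc1cc(C2c3cc(OCc4ccccc4)c(OC)cc3CC(=C)C2CO[Si](C(C)C)(C(C)C)C(C)C)ccc1OCc1ccccc1
F3 | step 8 | racemic trans (1S*,2R*) form of alcohol 15 | COc1cc(C2c3cc(OCc4ccccc4)c(OC)cc3CC(=C)C2CO)ccc1OCc1ccccc1
F4 | step 8 | [(1R,2S)-7-(benzyloxy)-1-[4-(benzyloxy)-3-methoxyphenyl]-6-methoxy-3-methylidene-1,2,3,4-tetrahydronaphthalen-2-yl]methanol (antipode of 15) | COc1cc([C@@H]2c3cc(OCc4ccccc4)c(OC)cc3CC(=C)[C@H]2CO)ccc1OCc1ccccc1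
F5 | step 10 | spiro-epoxide of 14 across C3=C9 (C1 and C2 as in 14, epoxide carbon as a mixture) | COc1cc([C@H]2c3cc(OCc4ccccc4)c(OC)cc3CC3(CO3)[C@@H]2CO[Si](C(C)C)(C(C)C)C(C)C)ccc1OCc1ccccc1
F6 | step 10 | [(3R,4S)-6-(benzyloxy)-4-[4-(benzyloxy)-3-methoxyphenyl]-7-methoxy-3-[(triisopropylsilyloxy)methyl]-3,4-dihydronaphthalen-2-yl]methanol (C1 and C2 of the skeleton as in 14) | COc1cc([C@H]2c3cc(OCc4ccccc4)c(OC)cc3C=C(CO)[C@@H]2CO[Si](C(C)C)(C(C)C)C(C)C)ccc1OCc1ccccc1
F7 | step 10 | (3R,4S)-6-(benzyloxy)-4-[4-(benzyloxy)-3-methoxyphenyl]-7-methoxy-3-[(triisopropylsilyloxy)methyl]-3,4-dihydronaphthalene-2-carbaldehyde | COc1cc([C@H]2c3cc(OCc4ccccc4)c(OC)cc3C=C(C=O)[C@@H]2CO[Si](C(C)C)(C(C)C)C(C)C)ccc1OCc1ccccc1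
F8 | step 10 | (3R,4S)-6-(benzyloxy)-4-[4-(benzyloxy)-3-methoxyphenyl]-3-(hydroxymethyl)-7-methoxy-3,4-dihydronaphthalene-2-carbaldehyde | COc1cc([C@H]2c3cc(OCc4ccccc4)c(OC)cc3C=C(C=O)[C@@H]2CO)ccc1OCc1ccccc1
F9 | step 11 | (7R,8S)-8-(4-hydroxy-3-methoxyphenyl)-7-(hydroxymethyl)-3-methoxy-6-methylidene-5,6,7,8-tetrahydronaphthalen-2-ol (C1 and C2 of the skeleton as in 15) | COc1cc([C@H]2c3cc(O)c(OC)cc3CC(=C)[C@@H]2CO)ccc1O
F10 | step 11 | triacetate of F9 (two aryl acetates, one primary acetate) | COc1cc([C@H]2c3cc(OC(C)=O)c(OC)cc3CC(=C)[C@@H]2COC(C)=O)ccc1OC(C)=O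
F11 | step 11 | allylic hydroperoxide from F10 (C3=C4 alkene, CH2OOH on C3) | COc1cc([C@H]2c3cc(OC(C)=O)c(OC)cc3C=C(COO)[C@@H]2COC(C)=O)ccc1OC(C)=O
F12 | step 11 | peracetate of F11 | COc1cc([C@H]2c3cc(OC(C)=O)c(OC)cc3C=C(COOC(C)=O)[C@@H]2COC(C)=O)ccc1OC(C)=O
F13 | step 11 | di-O-acetyl derivative of target 20 (both phenols acetylated) | COc1cc([C@H]2c3cc(OC(C)=O)c(OC)cc3C=C(C=O)[C@@H]2COC(C)=O)ccc1OC(C)=O
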